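Count in equivalents of the Qa charged. The red flask holds 1.30 equivalents of Qd and the ochre flask 1.94, and every yield below is a fraction of that same Qa charge. The flask asked about is red, carried on to a later time.

| setting | red | ochre | flask |
|---|---|---|---|
| Qa | 17 mM | 17 mM | 17 mM |
| Qd | 22.1 mM | 33 mM | 22.1 mM |
| Qb | 0.20 mM | 0.20 mM | 0.20 mM |
| remark | the very flask that is asked about, followed so far | run made earlier |  |
| time |  |  | 25 min |

| run | time / min | Qa / % | Qj / % |
|---|---|---|---|
| red | 0.333 | 62.8 | 37.0 |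
| red | 1.00 | 52.3 | 49.6 |
| red | 2.00 | 48.8 | 49.9 |
| red | 2.50 | 51.0 | 50.3 |
| red | 4.00 | 50.5 | 50.5 |
| red | 5.00 | 50.5 | 50.0 |
| ochre | 4.00 | 29.4 | 70.9 |
| ochre | 8.00 | 29.3 | 71.0 |
| ochre | 12.0 | 28.2 | 71.0 |
| ochre | 15.0 | 30.6 | 70.5 |
| ochre | 20.0 | 30.3 | 71.7 |
| ochre | 25.0 | 28.5 | 71.7 |

(standard deviation of a reading: 1 percentage point)

- percentages count the Qa that a species holds: one Qg counts as two
- on the list of suspects stand: Qd + Qe -> Qj + Qf; Qd -> Qn; Qd -> Qm; Qb -> 2 Qc; 2 Qe -> Qg; Qa + Qc -> Qh + Qe; Qa + Qf -> Qk + Qe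

- share of the Qa used up at 25 min
- Qj at 25 min, in percent of the Qa charged

Start with the main chain by itself. Qe takes a Qd and gives Qj and Qf, then Qf takes a Qa and gives Qk and Qe back, so one Qd turns one Qa into one Qj. Red has more Qd than Qa, so this reckoning puts Qj at a fraction of 1. But the red readings level at 50.2%, and the ochre readings at 71.1%.

Now add the decay Qd → Qn, which gives Qd a second exit. Take the Qd share, the Qj made per Qd charged, both counted as fractions of the Qa charge. At a fixed level of Qe both exits are first order in Qd, so at that level the share does not depend on the Qd charge, and the plateau is share times equivalents. Red reads 0.386 and ochre 0.366. In powers of ten, the plateaus differ by 0.152 and the equivalents by 0.174, so the plateau goes as Qd to the power 0.874, a reading close to first order.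

Then add the rest: Qb and Qc supply Qe, and 2 Qe → Qg removes it. The ochre readings show no late creep: Qj moves 0.8 percentage points between 4.00 min and 25.0 min, against a scatter of 1 point. So I commit to about 50.2% for both answers in red.

The forecast gave 50% and 50.2%, holding that “nothing restarts the chain and Qa is not slowly lost later”.

The flask gives 49.8% of Qa used up and 49.8% of Qj at 25 min.

    Qd + Qe → Qj + Qf (k = 3.80 × 10⁶ M⁻¹ s⁻¹)
    Qd → Qn (k = 0.0450 s⁻¹)
    Qd → Qm (k = 9.59 × 10⁻⁶ s⁻¹)
    Qb → 2 Qc (k = 2.31 × 10⁻⁵ s⁻¹)
    2 Qe → Qg (k = 5.80 × 10⁷ M⁻¹ s⁻¹)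
    Qa + Qc → Qh + Qe (k = 5.12 × 10⁷ M⁻¹ s⁻¹)
    Qa + Qf → Qk + Qe (k = 9.98 × 10⁵ M⁻¹ s⁻¹)

Qd is the limiting reagent in this flask, with 0% of its charge left at 25.0 min against 50% of the Qa. The Qd share of this flask now stands at 0.383. Take a neighbour, the same flask with 5.5 mM of Qd, which is 0.324 equiv: the share read from red times those equivalents gives 12.5% of Qj, and the neighbour gives 13.2%.

Readings and results are calculated for an exercise; noise was put on by code.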